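The readings stem from a simulated flask for an exercise; scatter was added.

Take substrate as the invariant of a stopped chain: each turn of the chain spends it, so where it stands still, no chain is turning.

| setting | dawn | autumn | flask |
|---|---|---|---|
| substrate | 0.25 M | 0.25 M | 0.25 M |
| partner | 2 equiv | 2 equiv | 2.00 equiv |
| transfer agent | 0.025 M | 0.025 M | 0.0250 M |
| protic impurity | 0.125 M | 0.19 M | 0.125 M |
| scavenger | 0.50 equiv | 0.50 equiv | 0.500 equiv |
| initiator | 5 mol% | 5 mol% | 5 mol% |
| temperature | 110 °C | 110 °C | 110 °C |
| remark | the very flask that is asked about, followed so far | run made earlier |  |
| time |  |  | 2.5 h |

- dawn (time / min: target / %, substrate / %): 12.0: 25.8, 63.8; 25.0: 27.1, 59.5; 40.0: 23.2, 58.3; 50.0: 22.1, 58.4; 60.0: 22.6, 57.3; 80.0: 18.7, 59.3; 90.0: 18.8, 58.9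
- autumn (time / min: target / %, substrate / %): 0.167: 0.5, 99.1; 0.500: 1.6, 95.9; 0.833: 3.0, 96.3; 1.33: 6.8, 93.7; 2.00: 6.6, 86.8; 2.50: 7.1, 85.0; 3.00: 10.6, 83.8

(readings scatter by 1 percentage point)

- alpha: at 2.5 h take out 90 % of the target then present, then wait 80 min
- eta: change nothing and wait 80 min more
- delta: at 2.5 h add partner, 100 % of the amount charged, then wait 80 min
- theta: at 2.5 h raise the temperature by 25 K, then wait 80 min

- in percentages every species weighs as the substrate in it: one ended chains counts as two
- for released group the idle adduct is counted in
- what is taken out of target is counted as made
- the numbers in the tables scatter by 1 percentage point (one standard deviation)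
- what may be going on: partner + first chain carrier -> target + second chain carrier; 2 first chain carrier -> ended chains; substrate + second chain carrier -> released group + first chain carrier; partner + protic impurity -> quenched reagent; scavenger + released group -> scavenged by-product; partner + released group <-> idle adduct; transfer agent + first chain carrier -> side product + idle radical; partner + target -> over-reaction product; substrate + initiating radical -> capped initiator + first chain carrier; initiator -> 2 initiating radical; 2 idle radical -> ended radicals
- additions bring no volume worth counting
- the earlier runs do not show what temperature does; that part of a forecast is a guess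

1. target, in percent of the substrate first charged, at 2.5 h
2. which option adds most target ("none" when 2 percentage points or less is all one gets) (alpha / eta / delta / theta / none)
3. target present, with what was taken out counted in, in percent of the substrate first charged, after alpha
4. target present, with what was taken out counted in, in percent of the substrate first charged, after theta

Read the dawn flask, the one asked about. Its substrate reads 58.3 % at 40.0 min and 58.9 % at 90.0 min, a shift less than the scatter of 1 percentage point. The autumn run, with more protic impurity, shows the chain at work: its substrate falls from 99.1 % to 83.8 % by 3.00 min. Hold that pace steady and the loss seen in the dawn flask takes 7.61 min, less than the 40.0 min of the first of those two readings.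

The bench rule says: substrate stopped, reaction over, take the yield from the last point, here 18.8 %. Test it on the target. Between 25.0 min and 90.0 min the dawn target falls from 27.1 % to 18.8 %, a drop of 8.3 points, more than the scatter. So the rule holds for substrate and breaks for target.

One listed step spends target without touching substrate: partner + target gives over-reaction product, at rate k[partner][target]. Take the whole charge of protic impurity off the partner and 0.375 M remains, more than the 0.0678 M of target read at 25.0 min, so I treat the loss as pseudo-first-order. The two readings then give a decay constant of 0.00563 /min, and from it the stalled half-life of target, the time in which the stopped dawn flask loses half its target, read here as 123 min.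

Here is the border of the rule: the wait from the last reading to 2.5 h is about half of that half-life, too long to ignore. My reckoning gives 13.4 %. I see no option that makes target, so I would answer none: alpha saves the part taken out, and the others wait or speed its loss.

The forecast says 14 % at 2.5 h, a little above mine, with none as best choice, 13.4 % after alpha and 5 % after theta. Its ground: “The chain is therefore dead after about 30 min”.

The flask holds 12.4 % target at 2.5 h; the best choice is none, with 11.9 % after alpha and 0.498 % after theta.

    partner + first chain carrier → target + second chain carrier (k = 1.10 × 10⁵ /M/min, Ea = 43.0 kJ/mol)
    2 first chain carrier → ended chains (k = 8.90 × 10⁷ /M/s, Ea = 22.0 kJ/mol)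
    substrate + second chain carrier → released group + first chain carrier (k = 2.40 × 10⁵ /M/min, Ea = 32.0 kJ/mol)
    partner + protic impurity → quenched reagent (k = 0.650 /M/min, Ea = 73.0 kJ/mol)
    scavenger + released group → scavenged by-product (k = 12.0 /M/min, Ea = 78.0 kJ/mol)
    partner + released group ⇌ idle adduct, settled at all times (K = 0.490 /M, ΔH = −17.0 kJ/mol)
    transfer agent + first chain carrier → side product + idle radical (kL = 19000 /M/s, Ea = 42.0 kJ/mol)
    partner + target → over-reaction product (k = 0.0240 /M/min, Ea = 104 kJ/mol)
    substrate + initiating radical → capped initiator + first chain carrier (k = 88000 /M/s, Ea = 25.0 kJ/mol)
    initiator → 2 initiating radical (k = 0.250 /min, Ea = 115 kJ/mol)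
    2 idle radical → ended radicals (k = 5.80 × 10⁶ /M/s, Ea = 31.0 kJ/mol)
    (constants at 110 °C)

At 150 min this flask holds 19.1 % over-reaction product, with substrate at 58.5 %. Start from 12.4 % and let the stalled half-life of 123 min run on to a reading of the same flask at 4.0 h: it gives 7.47 % target, and that reading holds 7.34 %.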